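| setting | Friday's | Monday's | Sunday's | flask |
|---|---|---|---|---|
| substrate | 0.050 M | 0.050 M | 0.050 M | 0.050 M |
| partner | 0.033 M | 0.049 M | 0.065 M | 0.0650 M |
| catalyst | 1.6 mM | 1.6 mM | 0.80 mM | 1.6 mM |
| remark | run made earlier | run made earlier | run made earlier |  |
| time |  |  |  | 30 min |

| run | time / min | target / % |
|---|---|---|
| Friday's | 4.00 | 46.7 |
| Friday's | 8.00 | 51.2 |
| Friday's | 10.0 | 52.3 |
| Friday's | 15.0 | 51.2 |
| Friday's | 20.0 | 50.8 |
| Monday's | 1.33 | 35.5 |
| Monday's | 2.50 | 51.9 |
| Monday's | 5.00 | 64.7 |
| Monday's | 10.0 | 71.0 |
| Monday's | 20.0 | 72.1 |
| Sunday's | 1.50 | 26.6 |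
| Sunday's | 5.00 | 56.3 |
| Sunday's | 8.00 | 64.6 |
| Sunday's | 12.0 | 69.4 |
| Sunday's | 20.0 | 71.2 |

(readings scatter by 0.5 percentage points)

1. amount of target in percent of the substrate charged, at 1.5 min, 8.0 min and 30 min



**One step.** In a one-step world Friday's and Monday's runs would have stopped when their limiting reagent, the partner, was spent: Friday's at 66.0% of the substrate charge, Monday's at 98.0%. Their last readings were 50.8% and 72.1%. So partner went somewhere else.

**The fork.** I followed one partner molecule. At each moment it either made target or was lost by itself, and I took the target exit to scale with s, the fraction of substrate left, and the loss exit not to. Let g be the partner lost per partner turned into target while the substrate is untouched, the inverse of a selectivity factor. The odds of loss are then g/s, and summing them gives partner lost = −g ln s, in fractions of the substrate charge.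

**Reading it.** Taking each run to stop with its partner spent, and s as what target left, Friday's run read 0.214 and Monday's 0.203. I carried their mean, the fork ratio at this catalyst charge: 0.209. Sunday's run, at half that catalyst, read 0.472, about twice as much. The new flask has Friday's catalyst, so I kept the smaller ratio.

**The bracket.** The flask holds Sunday's partner with a lower fork ratio, so Sunday's 71.2% was my floor. A floor on target caps the loss, and the cap gives a ceiling through s = exp(−loss/g): 94.0%. That ceiling gives a floor of 82.2%, that floor a ceiling of 89.9%, and that ceiling a floor of 85.4%. On this rule I committed to the bracket from 85.4% to 89.9% for 30 min.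

**The result.** The forecast, resting on “the partner decaying on its own, uncatalysed”, gave 45%, 79% and 86%, the last inside my bracket . The flask gave 45.7%, 81.9% and 86.2%, the last inside the bracket too .

    substrate + catalyst ⇌ catalyst + intermediate (K = 0.150, k = 10.0 L mol⁻¹ s⁻¹)
    partner + catalyst + intermediate → catalyst + target (k = 1300 L² mol⁻² s⁻¹)
    partner → decomposed reagent (k = 0.00210 s⁻¹)

**The exits.** At 1.19 min the flask's partner was going into target 2.4 times as fast as into decomposed reagent. By 30.0 min the flask held decomposed reagent equal to 43.8% of the substrate charge, and the fork ratio with the 12.0% of substrate then left gives 44.3%.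

The earlier runs and the new flask were generated by integration from invented constants.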